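**Strategy.** Ring C is cut at C2–C3 and C4–C4a. The heterodiene O1=C2 plus C8a=C4a of ring A is read as the O-aryl oxocarbenium ion of formaldehyde. The C3–C4 pair is read as an enol ether: a ring B styrene carrying a chiral alkoxy group on the carbon that becomes C4. One Lewis-acid annulation should close ring C, form both bonds and set C3; the alkoxy group is then removed from C4 by ionic reduction. The step exploits the symmetry of the prenylated phloroglucinol ring A, whose two ortho carbons (C4a, C8) are equivalent. The precursors are a ring A aryloxymethyl acetate and the (E)-enol ether of the ring B styrene with trans-2-phenylcyclohexanol.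

Key step: step 10

Remark on ring B: ordinary chromenylation of 2,4-dihydroxybenzaldehyde closes the pyran through O4 and gives the wrong isomer. Ring B needs the pyran oxygen ortho to the formyl carbon, so O4 is silylated first and the pyran is built from O2 by a propargyl Claisen sequence. A TIPS ether is chosen for O4' because it has to pass 170 °C and Cs2CO3.

Both enantiomers of trans-2-phenylcyclohexanol are commercial. The one that induces 3R in step 10 is chosen by trial and used in step 9.

**Route**

Step 1
Reactants: 1 phloroglucinol; 2 prenyl bromide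
Product: 3 2-(3-methylbut-2-enyl)benzene-1,3,5-triol
Conditions: 1 (3 equiv), DBU (1 equiv), THF, 0 °C to rt
Reagents that add atoms: none
Why: C-alkylation of the ambident phloroglucinol phenoxide with the primary allylic bromide is the usual entry to 2-prenylphloroglucinol, and the excess of triol should limit double prenylation.

Step 2
Reactants: 3 2-(3-methylbut-2-enyl)benzene-1,3,5-triol
Product: 4 1,3,5-tris(tert-butyldimethylsilyloxy)-2-(3-methylbut-2-enyl)benzene
Conditions: TBSCl (3.6 equiv), imidazole, DMF, rt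
Reagents that add atoms: TBSCl, CC(C)(C)[Si](C)(C)Cl
Why: Imidazole-promoted silylation of phenols should cap all three hydroxyls, so that no free phenol flanks the prenyl group in the later Lewis-acid steps.

Step 3
Reactants: 4 1,3,5-tris(tert-butyldimethylsilyloxy)-2-(3-methylbut-2-enyl)benzene
Product: 5 3,5-bis(tert-butyldimethylsilyloxy)-4-(3-methylbut-2-enyl)phenol
Conditions: K2CO3 (0.3 equiv), MeOH–THF 1:1, −10 to 0 °C, stopped when 4 is consumed
Reagents that add atoms: none
Why: Base-catalysed methanolysis of aryl silyl ethers is slowed by ortho substituents, so the ether para to the prenyl group (two ortho hydrogens) should cleave first, and the phenoxide formed should retard a second cleavage.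

Step 4
Reactants: 5 3,5-bis(tert-butyldimethylsilyloxy)-4-(3-methylbut-2-enyl)phenol
Product: 6 [3,5-bis(tert-butyldimethylsilyloxy)-4-(3-methylbut-2-enyl)phenoxy]methyl acetate
Conditions: NaH (1.05 equiv), THF–DMF 4:1, 0 °C; then BrCH2OAc (1.2 equiv), 0 °C to rt
Reagents that add atoms: bromomethyl acetate, CC(=O)OCBr
Why: Williamson-type SN2 alkylation of the sodium phenoxide with the very reactive α-acyloxy bromide should give the acetoxymethyl ether, and the brief cold basic conditions should spare the two silyl ethers.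

Step 5
Reactants: 7 2,4-dihydroxybenzaldehyde
Product: 8 2-hydroxy-4-(triisopropylsilyloxy)benzaldehyde
Conditions: TIPSCl (1.05 equiv), imidazole, CH2Cl2, 0 °C
Reagents that add atoms: TIPSCl, CC(C)[Si](Cl)(C(C)C)C(C)C
Why: Selective phenol silylation should occur at O4, which is the more acidic hydroxyl and is not hydrogen-bonded to the formyl group.

Step 6
Reactants: 8 2-hydroxy-4-(triisopropylsilyloxy)benzaldehyde
Product: 9 2-(2-methylbut-3-yn-2-yloxy)-4-(triisopropylsilyloxy)benzaldehyde
Conditions: 3-chloro-3-methylbut-1-yne (1.5 equiv), DBU, CuCl2 (1 mol %), MeCN, 0 °C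
Reagents that add atoms: 3-chloro-3-methylbut-1-yne, CC(C)(Cl)C#C
Why: Copper-catalysed propargylic etherification through a copper acetylide should O-alkylate even a chelated, acidic phenol with the tertiary propargylic chloride at 0 °C.

Step 7
Reactants: 9 2-(2-methylbut-3-yn-2-yloxy)-4-(triisopropylsilyloxy)benzaldehyde
Product: 11 2,2-dimethyl-5-(triisopropylsilyloxy)-2H-chromene-8-carbaldehyde, via allenylphenol 10 (not isolated)
Conditions: PhNEt2, 170 °C
Reagents that add atoms: none
Why: The aromatic propargyl Claisen rearrangement can only reach C3 because the other ortho carbon carries the formyl group, and the allenylphenol should close to the 2,2-dimethylchromene by 1,5-hydrogen shift and oxa-6π electrocyclisation, which puts the pyran oxygen ortho to the formyl carbon.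

Step 8
Reactants: 11 2,2-dimethyl-5-(triisopropylsilyloxy)-2H-chromene-8-carbaldehyde
Product: 12 (E)-8-(2-iodoethenyl)-2,2-dimethyl-5-(triisopropylsilyloxy)-2H-chromene
Conditions: CHI3 (2 equiv), CrCl2 (6 equiv), THF, 0 °C to rt
Reagents that add atoms: iodoform, IC(I)I
Why: The Takai olefination converts aryl aldehydes into (E)-vinyl iodides with high E selectivity and should leave the silyl ether and the chromene alkene alone.

Step 9
Reactants: 12 (E)-8-(2-iodoethenyl)-2,2-dimethyl-5-(triisopropylsilyloxy)-2H-chromene; 13 trans-2-phenylcyclohexanol (the enantiomer that delivers (3R)-15 in step 10)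
Product: 14 (E)-2,2-dimethyl-8-[2-(trans-2-phenylcyclohexyloxy)ethenyl]-5-(triisopropylsilyloxy)-2H-chromene
Conditions: 13 (1.5 equiv), CuI (10 mol %), 3,4,7,8-tetramethyl-1,10-phenanthroline (20 mol %), Cs2CO3 (1.5 equiv), toluene, 80 °C
Reagents that add atoms: none
Why: Ullmann-type copper-catalysed C–O coupling of vinyl iodides with alcohols proceeds with retention of alkene geometry, so the (E)-iodide should give the (E)-enol ether.

Step 10
Reactants: 6 [3,5-bis(tert-butyldimethylsilyloxy)-4-(3-methylbut-2-enyl)phenoxy]methyl acetate; 14 (E)-2,2-dimethyl-8-[2-(trans-2-phenylcyclohexyloxy)ethenyl]-5-(triisopropylsilyloxy)-2H-chromene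
Product: 15 (3R)-5,7-bis(tert-butyldimethylsilyloxy)-3-[2,2-dimethyl-5-(triisopropylsilyloxy)-2H-chromen-8-yl]-6-(3-methylbut-2-enyl)-4-(trans-2-phenylcyclohexyloxy)chroman (both C4 epimers)
Conditions: 14 (1.0 equiv), TMSOTf (1.2 equiv), 2,6-di-tert-butyl-4-methylpyridine (1.5 equiv), CH2Cl2, −78 °C; 6 (1.3 equiv) added over 1 h; Et3N quench at −78 °C
Reagents that add atoms: none
Why: Proposed new method: TMSOTf should abstract acetate from 6 to give the aryloxymethyl cation (O1=C2); the aryl-bearing carbon of enol ether 14 adds to C2 (C2–C3 bond), and the resulting C4 oxocarbenium ion, stabilised by the auxiliary oxygen, is captured by the ortho carbon of ring A (C4–C4a bond) with loss of a proton to the hindered pyridine. The closest known chemistry is the oxa-Povarov reaction (Lewis-acid formal [4+2] of aryl oxocarbenium ions from mixed acetals with alkenes to give chromans) together with Lewis-acid hetero-Diels–Alder reactions of 2-phenylcyclohexyl enol ethers; a formaldehyde-derived cation and auxiliary control in this setting have not been shown. Ring C closes by a 6-exo-trig Friedel–Crafts attack of C4a on the C4=O bond, which lies outside the new ring, and this should be fast because ring A carries three ether donors again once O1 is neutral. C3 is set in the first bond formation, where the phenyl group of the auxiliary covers one face of the s-trans (E)-enol ether and the E geometry kept from step 9 turns that facial choice into one configuration; C4 forms as a mixture that step 11 removes. The step needs chemoselectivity for the enol ether over the prenyl and chromene alkenes and over ring A of a second molecule (secured by the higher nucleophilicity of the enol ether and the slow addition of 6), regioselectivity for an isoflavan (secured by the enol ether polarity, which puts ring B on C3), and no site selectivity at ring A (its two ortho carbons are equivalent by symmetry).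

Step 11
Reactants: 15 (3R)-4-alkoxyisoflavan from step 10
Product: 16 (3R)-5,7-bis(tert-butyldimethylsilyloxy)-3-[2,2-dimethyl-5-(triisopropylsilyloxy)-2H-chromen-8-yl]-6-(3-methylbut-2-enyl)chroman
Conditions: Et3SiH (5 equiv), Et3SiOTf (0.2 equiv), CH2Cl2, −78 to −40 °C; Et3N quench
Reagents that add atoms: none
Why: In this ionic hydrogenation the silyl triflate should ionise the C4 ether to a benzylic cation stabilised by O5, O7 and O1 and the silane should deliver hydride before H3 is lost, so both C4 epimers converge on one isoflavan with C3 untouched, while the absence of protic acid protects the prenyl and chromene alkenes.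

Step 12
Reactants: 16 (3R)-tris-silylated isoflavan from step 11
Product: 17 (3R)-3-(5-hydroxy-2,2-dimethyl-2H-chromen-8-yl)-6-(3-methylbut-2-enyl)chroman-5,7-diol
Conditions: TBAF (4 equiv), AcOH (4 equiv), THF, 0 °C to rt, under argon
Reagents that add atoms: none
Why: Fluoride-mediated desilylation buffered with acetic acid should remove all three aryl silyl ethers without exposing the electron-rich triol as free phenoxides.

Step 13
Reactants: 17 (3R)-isoflavan triol from step 12
Product: 18 (3R)-3-[2,2-dimethyl-5-(triisopropylsilyloxy)-2H-chromen-8-yl]-6-(3-methylbut-2-enyl)-7-(triisopropylsilyloxy)chroman-5-ol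
Conditions: TIPSCl (2.2 equiv), imidazole, DMF, 0 °C to rt
Reagents that add atoms: TIPSCl, CC(C)[Si](Cl)(C(C)C)C(C)C
Why: Sterically controlled silylation should take O7 and O4', each with one ortho hydrogen, and leave O5, which sits between the prenyl group and C4, free.

Step 14
Reactants: 18 (3R)-7,4'-bis-TIPS isoflavan-5-ol from step 13
Product: 19 (3R)-3-[2,2-dimethyl-5-(triisopropylsilyloxy)-2H-chromen-8-yl]-5-methoxy-6-(3-methylbut-2-enyl)-7-(triisopropylsilyloxy)chroman
Conditions: MeI (3 equiv), K2CO3 (2 equiv), acetone, 45 °C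
Reagents that add atoms: iodomethane, CI
Why: Williamson O-methylation of the hindered phenoxide with the small electrophile MeI is little affected by the two ortho substituents, and aryl TIPS ethers tolerate K2CO3 in acetone.

Step 15
Reactants: 19 (3R)-5-methoxy-7,4'-bis-TIPS isoflavan from step 14
Product: 20 (3R)-3-(5-hydroxy-2,2-dimethyl-2H-chromen-8-yl)-5-methoxy-6-(3-methylbut-2-enyl)chroman-7-ol (target)
Conditions: TBAF (2.5 equiv), AcOH (2.5 equiv), THF, 0 °C to rt
Reagents that add atoms: none
Why: Buffered fluoride desilylation should free O7 and O4' without touching the methyl ether, the two alkenes or C3.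

**Compound list**

1 | phloroglucinol | Oc1cc(O)cc(O)c1 | starting material
2 | prenyl bromide | CC(C)=CCBr | starting material
3 | 2-(3-methylbut-2-enyl)benzene-1,3,5-triol | CC(C)=CCc1c(O)cc(O)cc1O | intermediate
4 | 1,3,5-tris(tert-butyldimethylsilyloxy)-2-(3-methylbut-2-enyl)benzene | CC(C)=CCc1c(O[Si](C)(C)C(C)(C)C)cc(O[Si](C)(C)C(C)(C)C)cc1O[Si](C)(C)C(C)(C)C | intermediate
5 | 3,5-bis(tert-butyldimethylsilyloxy)-4-(3-methylbut-2-enyl)phenol | CC(C)=CCc1c(O[Si](C)(C)C(C)(C)C)cc(O)cc1O[Si](C)(C)C(C)(C)C | intermediate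
6 | [3,5-bis(tert-butyldimethylsilyloxy)-4-(3-methylbut-2-enyl)phenoxy]methyl acetate | CC(=O)OCOc1cc(O[Si](C)(C)C(C)(C)C)c(CC=C(C)C)c(O[Si](C)(C)C(C)(C)C)c1 | intermediate
7 | 2,4-dihydroxybenzaldehyde | O=Cc1ccc(O)cc1O | starting material
8 | 2-hydroxy-4-(triisopropylsilyloxy)benzaldehyde | O=Cc1ccc(O[Si](C(C)C)(C(C)C)C(C)C)cc1O | intermediate
9 | 2-(2-methylbut-3-yn-2-yloxy)-4-(triisopropylsilyloxy)benzaldehyde | C#CC(C)(C)Oc1cc(O[Si](C(C)C)(C(C)C)C(C)C)ccc1C=O | intermediate
10 | 2-hydroxy-3-(3-methylbuta-1,2-dienyl)-4-(triisopropylsilyloxy)benzaldehyde (allenylphenol, formed in the flask in step 7) | CC(C)=C=Cc1c(O)c(C=O)ccc1O[Si](C(C)C)(C(C)C)C(C)C | intermediate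
11 | 2,2-dimethyl-5-(triisopropylsilyloxy)-2H-chromene-8-carbaldehyde | CC1(C)C=Cc2c(O[Si](C(C)C)(C(C)C)C(C)C)ccc(C=O)c2O1 | intermediate
12 | (E)-8-(2-iodoethenyl)-2,2-dimethyl-5-(triisopropylsilyloxy)-2H-chromene | CC1(C)C=Cc2c(O[Si](C(C)C)(C(C)C)C(C)C)ccc(/C=C/I)c2O1 | intermediate
13 | trans-2-phenylcyclohexanol (one enantiomer, drawn without its configuration here and in 14, 15 and F6–F8) | OC1CCCCC1c1ccccc1 | starting material
14 | (E)-2,2-dimethyl-8-[2-(trans-2-phenylcyclohexyloxy)ethenyl]-5-(triisopropylsilyloxy)-2H-chromene | CC1(C)C=Cc2c(O[Si](C(C)C)(C(C)C)C(C)C)ccc(/C=C/OC3CCCCC3c3ccccc3)c2O1 | intermediate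
15 | (3R)-5,7-bis(tert-butyldimethylsilyloxy)-3-[2,2-dimethyl-5-(triisopropylsilyloxy)-2H-chromen-8-yl]-6-(3-methylbut-2-enyl)-4-(trans-2-phenylcyclohexyloxy)chroman (C4 epimers) | CC(C)(C)[Si](C)(C)Oc1c(CC=C(C)C)c(O[Si](C)(C)C(C)(C)C)cc2c1C(OC1CCCCC1c1ccccc1)[C@H](c1ccc(O[Si](C(C)C)(C(C)C)C(C)C)c3c1OC(C)(C)C=C3)CO2 | intermediate
16 | (3R)-5,7-bis(tert-butyldimethylsilyloxy)-3-[2,2-dimethyl-5-(triisopropylsilyloxy)-2H-chromen-8-yl]-6-(3-methylbut-2-enyl)chroman | CC(C)(C)[Si](C)(C)Oc1c(CC=C(C)C)c(O[Si](C)(C)C(C)(C)C)cc2c1C[C@H](c1ccc(O[Si](C(C)C)(C(C)C)C(C)C)c3c1OC(C)(C)C=C3)CO2 | intermediate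
17 | (3R)-3-(5-hydroxy-2,2-dimethyl-2H-chromen-8-yl)-6-(3-methylbut-2-enyl)chroman-5,7-diol | Oc1c(CC=C(C)C)c(O)cc2c1C[C@H](c1ccc(O)c3c1OC(C)(C)C=C3)CO2 | intermediate
18 | (3R)-3-[2,2-dimethyl-5-(triisopropylsilyloxy)-2H-chromen-8-yl]-6-(3-methylbut-2-enyl)-7-(triisopropylsilyloxy)chroman-5-ol | Oc1c(CC=C(C)C)c(O[Si](C(C)C)(C(C)C)C(C)C)cc2c1C[C@H](c1ccc(O[Si](C(C)C)(C(C)C)C(C)C)c3c1OC(C)(C)C=C3)CO2 | intermediate
19 | (3R)-3-[2,2-dimethyl-5-(triisopropylsilyloxy)-2H-chromen-8-yl]-5-methoxy-6-(3-methylbut-2-enyl)-7-(triisopropylsilyloxy)chroman | COc1c(CC=C(C)C)c(O[Si](C(C)C)(C(C)C)C(C)C)cc2c1C[C@H](c1ccc(O[Si](C(C)C)(C(C)C)C(C)C)c3c1OC(C)(C)C=C3)CO2 | intermediate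
20 | (3R)-3-(5-hydroxy-2,2-dimethyl-2H-chromen-8-yl)-5-methoxy-6-(3-methylbut-2-enyl)chroman-7-ol | COc1c(CC=C(C)C)c(O)cc2c1C[C@H](c1ccc(O)c3c1OC(C)(C)C=C3)CO2 | target

**Totals**

Total step count: 15. Longest linear sequence: 11 steps (steps 5 to 15, from 2,4-dihydroxybenzaldehyde).

**Steps most likely to fail**

Step 10. The aryloxymethyl cation may alkylate ring A of a second molecule instead of the enol ether. Facial selectivity at C3 may be poor. The C4 oxocarbenium ion or the product ether may lose H3 and erase C3. The fallback is known chemistry: an inverse-demand hetero-Diels–Alder reaction of an ortho-quinone methide of ring A with the (1R,2S)-2-phenylcyclohexyl enol ether, followed by acetal reduction. It sets out from phenol 5 and enol ether F11 (structure 14 in its (1R,2S) form, made from the corresponding alcohol under the conditions of step 9) and comes back at 16.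
- Magnesium-mediated ortho-formylation of 5 (MgCl2, Et3N, paraformaldehyde, THF, reflux; the two ortho sites are equivalent) should give 2,4-bis(tert-butyldimethylsilyloxy)-6-hydroxy-3-(3-methylbut-2-enyl)benzaldehyde F1.
- Boc2O with iPr2NEt and catalytic DMAP should give the aryl tert-butyl carbonate of that aldehyde F2.
- NaBH4 at −20 °C with a cold acetic acid quench should give the corresponding 2-(hydroxymethyl)phenyl tert-butyl carbonate F3.
- t-BuMgCl at −78 °C in the presence of F11, then warming, moves the carbonate to the benzylic alkoxide and expels it. This releases the ring A ortho-quinone methide F4.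
- The methylene carbon of F4 (the future C4) bonds to the aryl-bearing carbon of F11 and its oxygen (O1) to the alkoxy-bearing carbon. This should give the (3R)-2-[(1R,2S)-2-phenylcyclohexyloxy]isoflavan F5, with C3 set by the auxiliary; the sense of induction needs the same check as in the main route.
- Et3SiH with catalytic Et3SiOTf, as in step 11, reduces the C2 acetal and returns to 16.

This forms C3–C4 and O1–C2 instead of C2–C3 and C4–C4a, and puts the auxiliary oxygen on C2.

Step 9. Cs2CO3 may eliminate HI from the vinyl iodide to give the arylacetylene, and C–O coupling with the hindered secondary alcohol may be slow. The fallback is a Wittig reaction; it sets out from aldehyde 11 and alcohol 13 and comes back at 14.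
- Alcohol 13 with paraformaldehyde and TMSCl should give trans-1-(chloromethoxy)-2-phenylcyclohexane F6.
- PPh3 in toluene should give [(trans-2-phenylcyclohexyl)oxymethyl]triphenylphosphonium chloride F7.
- The ylide of F7 (NaHMDS, THF, −78 °C to rt) with 11 should give 14 together with the (Z)-isomer of 14 F8, which is removed by chromatography on triethylamine-deactivated silica.

This avoids the vinyl iodide and the copper step but gives up stereospecificity.

Step 3. Methanolysis may not discriminate well between the three silyl ethers, or may run on to diols. The fallback differentiates the oxygens by acylation before silylation; it sets out from triol 3 and comes back at 5.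
- Pivaloyl chloride (1.0 equiv), pyridine, CH2Cl2, −40 °C should acylate the hydroxyl para to the prenyl group, the only one without an ortho substituent, to give 3,5-dihydroxy-4-(3-methylbut-2-enyl)phenyl pivalate F9.
- TBSCl and imidazole should give 3,5-bis(tert-butyldimethylsilyloxy)-4-(3-methylbut-2-enyl)phenyl pivalate F10.
- DIBAL-H in CH2Cl2 at −78 °C removes the pivalate reductively without touching the aryl silyl ethers and gives 5.

**Further compounds**

F1 | step 10 | 2,4-bis(tert-butyldimethylsilyloxy)-6-hydroxy-3-(3-methylbut-2-enyl)benzaldehyde | O=Cc1c(O)cc(O[Si](C)(C)C(C)(C)C)c(CC=C(C)C)c1O[Si](C)(C)C(C)(C)C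
F2 | step 10 | 3,5-bis(tert-butyldimethylsilyloxy)-2-formyl-4-(3-methylbut-2-enyl)phenyl tert-butyl carbonate | O=Cc1c(OC(=O)OC(C)(C)C)cc(O[Si](C)(C)C(C)(C)C)c(CC=C(C)C)c1O[Si](C)(C)C(C)(C)C
F3 | step 10 | 3,5-bis(tert-butyldimethylsilyloxy)-2-(hydroxymethyl)-4-(3-methylbut-2-enyl)phenyl tert-butyl carbonate | OCc1c(OC(=O)OC(C)(C)C)cc(O[Si](C)(C)C(C)(C)C)c(CC=C(C)C)c1O[Si](C)(C)C(C)(C)C
F4 | step 10 | 3,5-bis(tert-butyldimethylsilyloxy)-6-methylidene-4-(3-methylbut-2-enyl)cyclohexa-2,4-dien-1-one (ortho-quinone methide, not isolated) | C=C1C(=O)C=C(O[Si](C)(C)C(C)(C)C)C(CC=C(C)C)=C1O[Si](C)(C)C(C)(C)C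
F5 | step 10 | (3R)-5,7-bis(tert-butyldimethylsilyloxy)-3-[2,2-dimethyl-5-(triisopropylsilyloxy)-2H-chromen-8-yl]-6-(3-methylbut-2-enyl)-2-[(1R,2S)-2-phenylcyclohexyloxy]chroman (C2 epimers) | CC(C)(C)[Si](C)(C)Oc1c(CC=C(C)C)c(O[Si](C)(C)C(C)(C)C)cc2c1C[C@H](c1ccc(O[Si](C(C)C)(C(C)C)C(C)C)c3c1OC(C)(C)C=C3)C(O[C@@H]1CCCC[C@H]1c1ccccc1)O2
F11 | step 10 | (E)-2,2-dimethyl-8-{2-[(1R,2S)-2-phenylcyclohexyloxy]ethenyl}-5-(triisopropylsilyloxy)-2H-chromene | CC1(C)C=Cc2c(O[Si](C(C)C)(C(C)C)C(C)C)ccc(/C=C/O[C@@H]3CCCC[C@H]3c3ccccc3)c2O1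
F6 | step 9 | trans-1-(chloromethoxy)-2-phenylcyclohexane | ClCOC1CCCCC1c1ccccc1
F7 | step 9 | [(trans-2-phenylcyclohexyl)oxymethyl]triphenylphosphonium chloride | [Cl-].c1ccccc1[P+](c1ccccc1)(c1ccccc1)COC1CCCCC1c1ccccc1
F8 | step 9 | (Z)-2,2-dimethyl-8-[2-(trans-2-phenylcyclohexyloxy)ethenyl]-5-(triisopropylsilyloxy)-2H-chromene | CC1(C)C=Cc2c(O[Si](C(C)C)(C(C)C)C(C)C)ccc(/C=C\OC3CCCCC3c3ccccc3)c2O1
F9 | step 3 | 3,5-dihydroxy-4-(3-methylbut-2-enyl)phenyl pivalate | CC(C)=CCc1c(O)cc(OC(=O)C(C)(C)C)cc1O
F10 | step 3 | 3,5-bis(tert-butyldimethylsilyloxy)-4-(3-methylbut-2-enyl)phenyl pivalate | CC(C)=CCc1c(O[Si](C)(C)C(C)(C)C)cc(OC(=O)C(C)(C)C)cc1O[Si](C)(C)C(C)(C)C
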